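**Plan**

1. Numbering used throughout (daucane): C1 = quaternary ring-fusion carbon (methyl C15), C2/C3 = ring CH2, C4 = carbinol carbon (isopropyl), C5 = ring-fusion CH, C6 = acyloxy carbon, C7 = CH2, C8 (methyl C14)=C9, C10 = ketone. Cuts, in order: the ester C–O; the C8=C9 unsaturation (back to the saturated ketone); C1–C5 together with C8–C9, which opens both rings to one acyclic chain; then C1–C10 and C6–C7, which leaves the ten carbons C1–C6, C15 and isopropyl of (S)-terpinen-4-ol.
2. Forward: ozonolysis opens terpinen-4-ol to a keto aldehyde; a propenyl unit (C7, C8, C14) is put on C6 and an ethoxyvinyl unit (C10, C9) on C1; one cationic (4+3) cycloaddition then closes the cyclopentane and the cycloheptane together.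
3. Enabling feature: the C4 hydroxyl and the C6 oxygen are 1,3-related, so silicon can tie them into a temporary 4H-1,3,2-dioxasiline (ring atoms Si, O4, C4, C5, C6, O6). This locks C5=C6–C7=C8 as a 2-silyloxydiene three atoms (C2–C3–C4) away from the allyl cation C1–C10–C9. The silicon ring and the ethyl enol ether are not in the target and are hydrolysed after ring closure.
4. Stereochemistry: C4 from the chiral pool; C5 from the temporary ring (cis delivery across C4–C5); C1 from the extended approach of the planar cation, through which both carbinol epimers converge; C6 from hydroxyl-directed hydride delivery from O4; the uncontrolled C8 centre is erased by the final dehydrogenation.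

Key step: step 6

Assumption: (S)-(+)-terpinen-4-ol is taken as purchasable in high enantiomeric purity; it is the only source of absolute configuration in the route.

**Route**

Step 1
Reactants: 1 (S)-(+)-terpinen-4-ol
Product: 3 (3S)-3-hydroxy-6-oxo-3-(propan-2-yl)heptanal, via secondary ozonide 2 (not isolated)
Conditions: O3, CH2Cl2, −78 °C; then Me2S, −78 → 25 °C; used crude
Reagents that add atoms: ozone, [O-][O+]=O
Why: Ozonolysis with reductive work-up (Criegee mechanism) should cleave the only C=C of 1 to the C6 aldehyde and the C1 methyl ketone, leaving the tertiary carbinol (C4) and its configuration untouched.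

Step 2
Reactants: 3 (3S)-3-hydroxy-6-oxo-3-(propan-2-yl)heptanal; 4 (E)-1-bromoprop-1-ene
Product: 5 (5S,8E)-5,7-dihydroxy-5-(propan-2-yl)dec-8-en-2-one (both C7 epimers)
Conditions: 4 (2 equiv), CrCl2 (4 equiv), NiCl2 (2 mol %), DMF, 25 °C
Reagents that add atoms: (E)-1-bromoprop-1-ene 4, C/C=C/Br
Why: In the Nozaki–Hiyama–Kishi coupling the alkenylchromium reagent should add to the aldehyde much faster than to the ketone, tolerate the free hydroxyl and keep the E geometry; the new carbinol centre is formed as a mixture that step 3 removes.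

Step 3
Reactants: 5 (5S,8E)-5,7-dihydroxy-5-(propan-2-yl)dec-8-en-2-one
Product: 6 (5S,8E)-5-hydroxy-5-(propan-2-yl)dec-8-ene-2,7-dione
Conditions: MnO2 (15 equiv), CH2Cl2, 25 °C
Reagents that add atoms: none
Why: MnO2 oxidises the allylic secondary alcohol selectively under neutral conditions, which should spare the tertiary aldol (no retro-aldol) and give the E enone; no stereocentre is formed.

Step 4
Reactants: 6 (5S,8E)-5-hydroxy-5-(propan-2-yl)dec-8-ene-2,7-dione; 7 di(propan-2-yl)silyl bis(trifluoromethanesulfonate)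
Product: 9 4-[(4R)-2,2,4-tri(propan-2-yl)-6-[(E)-prop-1-enyl]-4H-1,3,2-dioxasilin-4-yl]butan-2-one, via tertiary silyl ether monotriflate 8 (not isolated)
Conditions: 7 (1.1 equiv), 2,6-lutidine (1.2 equiv), CH2Cl2, −40 → 0 °C; then Et3N (3 equiv), 0 → 25 °C
Reagents that add atoms: di(propan-2-yl)silyl bis(trifluoromethanesulfonate) 7, CC(C)[Si](OS(=O)(=O)C(F)(F)F)(OS(=O)(=O)C(F)(F)F)C(C)C
Why: Under 2,6-lutidine the silyl triflate should silylate the hydroxyl without enol-silylating ketones, and Et3N should then drive intramolecular enol silylation (silyl triflate/amine soft enolisation) of the adjacent C6 ketone through a six-membered ring, which fixes deprotonation at C5 and leaves the remote methyl ketone free; no stereocentre is formed.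

Step 5
Reactants: 9 4-[(4R)-2,2,4-tri(propan-2-yl)-6-[(E)-prop-1-enyl]-4H-1,3,2-dioxasilin-4-yl]butan-2-one; 10 ethyl vinyl ether
Product: 12 (3RS)-2-ethoxy-3-methyl-5-[(4R)-2,2,4-tri(propan-2-yl)-6-[(E)-prop-1-enyl]-4H-1,3,2-dioxasilin-4-yl]pent-1-en-3-ol, via 1-ethoxyvinyllithium 11 (not isolated)
Conditions: 10, t-BuLi, THF, −78 → 0 °C; then 9, −78 °C; aq. NaHCO3 work-up; used crude
Reagents that add atoms: ethyl vinyl ether 10, C=COCC (delivered as 1-ethoxyvinyllithium 11, [Li]C(=C)OCC)
Why: 1,2-Addition of the α-alkoxyvinyllithium to the methyl ketone should proceed at −78 °C without attack on the hindered silyl dienol ether; the new C1 carbinol is a mixture of epimers, both of which converge in step 6.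

Step 6
Reactants: 12 (3RS)-2-ethoxy-3-methyl-5-[(4R)-2,2,4-tri(propan-2-yl)-6-[(E)-prop-1-enyl]-4H-1,3,2-dioxasilin-4-yl]pent-1-en-3-ol
Product: 15 tricyclic bis(enol ether): trans-fused cyclopentane–cycloheptadiene with O4 and O6 still bridged by Si(i-Pr)2 (C6=C7 silyl enol ether) and an ethyl enol ether at C10 (C9=C10); C8 epimers, via 2-ethoxyallyl cation triflate 13 (not isolated), via O-ethyl oxocarbenium cycloadduct triflate 14 (not isolated)
Conditions: Tf2O (1.1 equiv), 2,6-lutidine (3 equiv), CH2Cl2 (0.01 M), −78 °C; then Et3N, aq. NaHCO3; used crude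
Reagents that add atoms: none
Why: Proposed new method: Tf2O converts the tertiary 2-ethoxyallylic alcohol (either C1 epimer) into a triflate that ionises at −78 °C to the planar 2-ethoxyallyl cation 13 (C1–C10–C9), which should be captured across C5 and C8 of the s-cis 2-silyloxydiene held in the dioxasiline ring, either concertedly but asynchronously or in fast steps (C1–C5 first, then C9–C8), giving oxocarbenium ion 14 that 2,6-lutidine deprotonates at C9; the closest known reaction type is the intramolecular (4+3) cycloaddition of alkoxyallyl cations, generated from 2-alkoxyallylic alcohols with Tf2O and 2,6-lutidine, with tethered 1,3-dienes, and the new element is a ring-locked 2-silyloxydiene as the four-carbon partner. The cyclopentane closes in a 5-exo mode (C5 attacks the cation terminus C1, the C10=C9 enol ether staying outside the ring) and the cycloheptene in a 7-endo mode (C9 bonds to the allyl-cation terminus C8, leaving the C6=C7 silyl enol ether inside the ring). C5 is controlled by the temporary ring: the C2–C3 tether can reach only the C5 face on the side of C3, so the cyclopentane is cis-fused to the dioxasiline and C6 ends up cis to O4 (H5 anti to O4). C1 is controlled by the approach geometry: in the extended arrangement expected for an electrophilic alkoxyallyl cation the small C1 methyl, not the ethoxyvinyl arm, lies over the dioxasiline ring, which gives the trans ring fusion (methyl cis to O4); C8 is not controlled because step 10 removes it. The step needs (4+3) closure at C8 in preference to (3+2) closure at C6 or proton loss from the cation, which the s-cis bias of the 2-oxygenated diene, the proximity of C9 to C8 after the first bond, and the low temperature with a hindered base should secure.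

Step 7
Reactants: 15 tricyclic bis(enol ether)
Product: 16 (3R,3aR,8aS)-3-hydroxy-6,8a-dimethyl-3-(propan-2-yl)perhydroazulene-4,8-dione (C6-methyl epimers; locants as in the target)
Conditions: 48% aq. HF, MeCN, 0 °C
Reagents that add atoms: water, O
Why: Fluoride should cleave both Si–O bonds and the aqueous acid should hydrolyse the ethyl enol ether (protonation at C9, hydration of the oxocarbenium ion), unmasking the C6 and C10 ketones; C7 and C9 become CH2, so no stereocentre arises, and the mild acid at 0 °C is chosen to spare the tertiary β-hydroxy ketone.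

Step 8
Reactants: 16 (3R,3aR,8aS)-3-hydroxy-6,8a-dimethyl-3-(propan-2-yl)perhydroazulene-4,8-dione
Product: 17 (3R,3aS,4S,8aS)-3,4-dihydroxy-6,8a-dimethyl-3-(propan-2-yl)perhydroazulen-8-one (C6-methyl epimers; locants as in the target)
Conditions: Me4NBH(OAc)3 (5 equiv), MeCN/AcOH (1:1), −30 → −20 °C
Reagents that add atoms: none
Why: In the Evans–Saksena hydroxyl-directed reduction boron binds the C4 oxygen and hydride is delivered through a six-membered transition state to the C6 carbonyl face syn to O4, which should set the C6 hydroxyl anti to O4 (1,3-anti diol) and leave the neopentyl C10 ketone, which has no suitably placed hydroxyl, unreduced.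

Step 9
Reactants: 17 (3R,3aS,4S,8aS)-3,4-dihydroxy-6,8a-dimethyl-3-(propan-2-yl)perhydroazulen-8-one; 18 3,4,5-trimethoxybenzoyl chloride
Product: 19 (3R,3aS,4S,8aS)-3-hydroxy-6,8a-dimethyl-8-oxo-3-(propan-2-yl)perhydroazulen-4-yl 3,4,5-trimethoxybenzoate (C6-methyl epimers)
Conditions: 18 (1.5 equiv), DMAP (0.2 equiv), pyridine, CH2Cl2, 0 → 25 °C
Reagents that add atoms: 3,4,5-trimethoxybenzoyl chloride 18, COc1cc(C(Cl)=O)cc(OC)c1OC
Why: DMAP-catalysed acylation should take the secondary C6 hydroxyl only, since the tertiary C4 hydroxyl is too hindered; no stereocentre is affected.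

Step 10
Reactants: 19 (3R,3aS,4S,8aS)-3-hydroxy-6,8a-dimethyl-8-oxo-3-(propan-2-yl)perhydroazulen-4-yl 3,4,5-trimethoxybenzoate
Product: 20 (3R,3aS,4S,8aS)-3-hydroxy-6,8a-dimethyl-8-oxo-3-(propan-2-yl)-1,2,3,3a,4,5,8,8a-octahydroazulen-4-yl 3,4,5-trimethoxybenzoate
Conditions: IBX (2.5 equiv), DMSO/fluorobenzene (1:2), 70 °C
Reagents that add atoms: none
Why: IBX dehydrogenation of the ketone goes through the enol, which can form only toward C9 because C1 is quaternary, so C8=C9 should be introduced regiospecifically and both C8 epimers should converge on the target, while the aryl ester and tertiary alcohol are inert to IBX.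

**Compound list**

1 | (S)-(+)-terpinen-4-ol, (1S)-4-methyl-1-(propan-2-yl)cyclohex-3-en-1-ol | CC1=CC[C@](O)(C(C)C)CC1 | starting material
2 | secondary ozonide (bridged 1,2,4-trioxolane) of 1 | CC12CC[C@@](O)(C(C)C)CC(OO1)O2 | intermediate
3 | (3S)-3-hydroxy-6-oxo-3-(propan-2-yl)heptanal | O=CC[C@](O)(C(C)C)CCC(C)=O | intermediate
4 | (E)-1-bromoprop-1-ene | C/C=C/Br | starting material
5 | (5S,8E)-5,7-dihydroxy-5-(propan-2-yl)dec-8-en-2-one (C7 epimers) | C/C=C/C(O)C[C@](O)(C(C)C)CCC(C)=O | intermediate
6 | (5S,8E)-5-hydroxy-5-(propan-2-yl)dec-8-ene-2,7-dione | C/C=C/C(=O)C[C@](O)(C(C)C)CCC(C)=O | intermediate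
7 | di(propan-2-yl)silyl bis(trifluoromethanesulfonate) | CC(C)[Si](OS(=O)(=O)C(F)(F)F)(OS(=O)(=O)C(F)(F)F)C(C)C | starting material
8 | tertiary silyl ether monotriflate of 6 (O4–Si(i-Pr)2–OTf) | C/C=C/C(=O)C[C@](O[Si](OS(=O)(=O)C(F)(F)F)(C(C)C)C(C)C)(C(C)C)CCC(C)=O | intermediate
9 | 4-[(4R)-2,2,4-tri(propan-2-yl)-6-[(E)-prop-1-enyl]-4H-1,3,2-dioxasilin-4-yl]butan-2-one | C/C=C/C1=C[C@](C(C)C)(CCC(C)=O)O[Si](C(C)C)(C(C)C)O1 | intermediate
10 | ethyl vinyl ether | C=COCC | starting material
11 | 1-ethoxyvinyllithium | [Li]C(=C)OCC | intermediate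
12 | (3RS)-2-ethoxy-3-methyl-5-[(4R)-2,2,4-tri(propan-2-yl)-6-[(E)-prop-1-enyl]-4H-1,3,2-dioxasilin-4-yl]pent-1-en-3-ol | C=C(OCC)C(C)(O)CC[C@@]1(C(C)C)C=C(/C=C/C)O[Si](C(C)C)(C(C)C)O1 | intermediate
13 | 2-ethoxyallyl cation (C1–C10–C9) triflate derived from 12 | C=C(OCC)[C+](C)CC[C@@]1(C(C)C)C=C(/C=C/C)O[Si](C(C)C)(C(C)C)O1.[O-]S(=O)(=O)C(F)(F)F | intermediate
14 | O-ethyl oxocarbenium cycloadduct triflate | CC[O+]=C1CC(C)C=C2O[Si](C(C)C)(C(C)C)O[C@@]3(C(C)C)CC[C@@]1(C)[C@@H]23.[O-]S(=O)(=O)C(F)(F)F | intermediate
15 | tricyclic bis(enol ether): trans-fused 5–7 bicycle, O4–Si(i-Pr)2–O6 ring retained (C6=C7), ethyl enol ether at C10 (C9=C10), C8 epimers | CCOC1=CC(C)C=C2O[Si](C(C)C)(C(C)C)O[C@@]3(C(C)C)CC[C@@]1(C)[C@@H]23 | intermediate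
16 | (3R,3aR,8aS)-3-hydroxy-6,8a-dimethyl-3-(propan-2-yl)perhydroazulene-4,8-dione (C6-methyl epimers) | CC1CC(=O)[C@H]2[C@](O)(C(C)C)CC[C@]2(C)C(=O)C1 | intermediate
17 | (3R,3aS,4S,8aS)-3,4-dihydroxy-6,8a-dimethyl-3-(propan-2-yl)perhydroazulen-8-one (C6-methyl epimers) | CC1C[C@H](O)[C@H]2[C@](O)(C(C)C)CC[C@]2(C)C(=O)C1 | intermediate
18 | 3,4,5-trimethoxybenzoyl chloride | COc1cc(C(Cl)=O)cc(OC)c1OC | starting material
19 | (3R,3aS,4S,8aS)-3-hydroxy-6,8a-dimethyl-8-oxo-3-(propan-2-yl)perhydroazulen-4-yl 3,4,5-trimethoxybenzoate (C6-methyl epimers) | COc1cc(C(=O)O[C@H]2CC(C)CC(=O)[C@@]3(C)CC[C@@](O)(C(C)C)[C@H]23)cc(OC)c1OC | intermediate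
20 | (3R,3aS,4S,8aS)-3-hydroxy-6,8a-dimethyl-8-oxo-3-(propan-2-yl)-1,2,3,3a,4,5,8,8a-octahydroazulen-4-yl 3,4,5-trimethoxybenzoate | COc1cc(C(=O)O[C@H]2CC(C)=CC(=O)[C@@]3(C)CC[C@@](O)(C(C)C)[C@H]23)cc(OC)c1OC | target

Total step count: 10. Longest linear sequence: 10 steps (1 → 20).

**Steps most likely to fail**

Step 6. The cation may close in the (3+2) sense onto C6 or lose a proton before cyclising, or the compact approach may compete and erode the trans ring fusion, which cannot be corrected later because C1 is quaternary. The fallback sets out from 12 and comes back at 16; it moves the oxygen off the diene so that the ring closure becomes the established alkoxyallyl-cation (4+3) cycloaddition onto a simple tethered diene.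
- MeLi (THF, 0 °C) should cleave the enol Si–O bond to the lithium dienolate, leaving a methyldi(propan-2-yl)silyl ether on O4; trapping with PhNTf2 should give the dienyl triflate F1.
- Reduction with Pd(OAc)2, PPh3, Bu3N and HCO2H should give the (E,E)-diene F2.
- Tf2O and 2,6-lutidine at −78 °C should give the ethyl enol ether cycloadduct F3, hydrolysed by dilute aqueous acid to the cycloheptenone F4 (C6=C7). Without the silicon ring the C5 face is no longer fixed, so the trans-fused isomer with H5 anti to O4 would have to be separated here.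
- mCPBA should give the epoxide F5 (either face serves).
- LiAlH4 should open the epoxide at the less hindered C7 and reduce C10, giving the diol F6.
- Dess–Martin periodinane should give the dione silyl ether F7.
- HF·pyridine should free the tertiary hydroxyl to give 16.

Step 4. The silyl bis-triflate may enol-silylate the unhindered remote methyl ketone or link two molecules instead of closing the ring, and silylation of the hindered tertiary hydroxyl may be slow. The fallback sets out from 6 and comes back at 9; it takes the competing ketone out of play by a temporary change of oxidation level at C1.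
- NaBH4 in MeOH/CH2Cl2 at −78 °C (saturated ketone reduced in preference to the enone) should give the hydroxy enone F8.
- Ac2O and pyridine should acetylate only the secondary hydroxyl to give the acetate F9.
- Reagent 7 with 2,6-lutidine, then Et3N, should now close the ring without competition to give the dioxasiline acetate F10.
- i-Bu2AlH at −78 °C should remove the acetate to give the dioxasiline alcohol F11.
- Dess–Martin periodinane buffered with pyridine should return the methyl ketone 9.

Step 10. The hindered ketone may convert slowly, and forcing the reaction may over-oxidise the enone to a dienone or cause loss of the trimethoxybenzoate from its vinylogous β-position. The fallback sets out from 19 and comes back at 20; it replaces direct oxidation by a Saegusa–Ito sequence at room temperature.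
- TMSOTf and Et3N should give the C9=C10 trimethylsilyl enol ether with O4 also silylated, F12.
- Pd(OAc)2 in MeCN should give the O4-silylated enone F13.
- HF·pyridine should remove the silyl ether to give 20.

**Further compounds**

F1 | step 6 | dienyl triflate of 12 after enol Si–O cleavage: O4 methyldi(propan-2-yl)silyl ether, C5=C6(OTf)–C7=C8 | C=C(OCC)C(C)(O)CC[C@](C(C)C)(O[Si](C)(C(C)C)C(C)C)/C=C(/C=C/C)OS(=O)(=O)C(F)(F)F
F2 | step 6 | (E,E)-diene carbinol: O4 silyl ether, C5=C6–C7=C8 diene without oxygen at C6 | C=C(OCC)C(C)(O)CC[C@](C(C)C)(O[Si](C)(C(C)C)C(C)C)/C=C/C=C/C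
F3 | step 6 | ethyl enol ether (4+3) cycloadduct of F2 (C9=C10 enol ether, C6=C7 alkene, O4 silyl ether) | CCOC1=CC(C)C=C[C@H]2[C@](O[Si](C)(C(C)C)C(C)C)(C(C)C)CC[C@]12C
F4 | step 6 | cycloheptenone from hydrolysis of F3 (C10 ketone, C6=C7 alkene, O4 silyl ether) | CC1C=C[C@H]2[C@](O[Si](C)(C(C)C)C(C)C)(C(C)C)CC[C@]2(C)C(=O)C1
F5 | step 6 | C6–C7 epoxide of F4 | CC1C2OC2[C@H]3[C@](O[Si](C)(C(C)C)C(C)C)(C(C)C)CC[C@]3(C)C(=O)C1
F6 | step 6 | C6,C10-diol from hydride opening and ketone reduction of F5 | CC1CC(O)[C@H]2[C@](O[Si](C)(C(C)C)C(C)C)(C(C)C)CC[C@]2(C)C(O)C1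
F7 | step 6 | O4-silylated 6,10-dione (silyl ether of 16) | CC1CC(=O)[C@H]2[C@](O[Si](C)(C(C)C)C(C)C)(C(C)C)CC[C@]2(C)C(=O)C1
F8 | step 4 | (5S,8E)-2,5-dihydroxy-5-(propan-2-yl)dec-8-en-7-one (C2 epimers) | C/C=C/C(=O)C[C@](O)(C(C)C)CCC(C)O
F9 | step 4 | 2-acetate of F8 | C/C=C/C(=O)C[C@](O)(C(C)C)CCC(C)OC(C)=O
F10 | step 4 | dioxasiline acetate (9 with the ketone replaced by CH–OAc) | C/C=C/C1=C[C@](C(C)C)(CCC(C)OC(C)=O)O[Si](C(C)C)(C(C)C)O1
F11 | step 4 | dioxasiline alcohol (9 with the ketone replaced by CH–OH) | C/C=C/C1=C[C@](C(C)C)(CCC(C)O)O[Si](C(C)C)(C(C)C)O1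
F12 | step 10 | bis(trimethylsilyl) derivative of 19: C9=C10 silyl enol ether and O4 silyl ether | COc1cc(C(=O)O[C@H]2CC(C)C=C(O[Si](C)(C)C)[C@@]3(C)CC[C@@](O[Si](C)(C)C)(C(C)C)[C@H]23)cc(OC)c1OC
F13 | step 10 | O4-trimethylsilyl ether of 20 | COc1cc(C(=O)O[C@H]2CC(C)=CC(=O)[C@@]3(C)CC[C@@](O[Si](C)(C)C)(C(C)C)[C@H]23)cc(OC)c1OC
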